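**Retrosynthetic overview**
1. The target is (2S)-5,7-dihydroxy-4'-methoxy-6-prenylflavanone. Ring C is cut at O1–C2 and C3–C4 after lowering C4 from the ketone to the methyl-ether level, which gives a 4-methoxy ortho-quinone methide (from salicylaldehyde 8) and 4-methoxystyrene 9, joined by an enantioselective inverse-electron-demand oxa-[4+2] cycloaddition.
2. Enabling feature: O1–C8a–C4a–C4 of rings A/C is a salicyloyl unit, that is a latent 1-oxadiene (phenol oxygen, two arene carbons, benzylic carbon). C2–C3 carries the para-methoxyphenyl donor on C2, so the styrene polarity matches (CH2 to C4, benzylic carbon to oxygen).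
3. The 6-prenyl (not 8-prenyl) pattern is fixed before the key step: 8 has a single free ortho-hydroxyl, para to the prenyl group, and both oxygens flanking the prenyl group are MOM ethers.
4. Aldehyde 8 comes from resorcinol by bis-MOM protection, directed ortho-lithiation/prenylation, sterically controlled C–H borylation/oxidation and ortho-formylation.
5. Rings A and B are bought in (resorcinol, 4-methoxystyrene); ring C is the only ring formed (step 5). C4 is then returned to the ketone (hydrolysis, oxidation) and the MOM groups are removed.

Key step: step 5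

Assumption: the sense of induction of the confined chiral acid in step 5 cannot be predicted with confidence. Whichever catalyst enantiomer delivers the (2S) series is to be used.

**Step 1**
Reactants: 1 resorcinol
Product: 2 1,3-bis(methoxymethoxy)benzene
Conditions: MOMCl (2.5 equiv), i-Pr2NEt (3 equiv), CH2Cl2, 0 °C → rt
Reagents that add atoms: chloromethyl methyl ether (MOMCl), COCCl
Why: O-alkylation of both phenols by the highly reactive α-chloro ether (Williamson-type etherification) should install the two groups that later direct lithiation and cap the oxygens beside the prenyl group.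

**Step 2**
Reactants: 2 1,3-bis(methoxymethoxy)benzene
Product: 4 1,3-bis(methoxymethoxy)-2-(3-methylbut-2-en-1-yl)benzene, via 2,6-bis(methoxymethoxy)phenyllithium 3 (not isolated)
Conditions: n-BuLi (1.1 equiv), THF, 0 °C → rt; then prenyl bromide (1.2 equiv), −78 °C → rt
Reagents that add atoms: prenyl bromide (1-bromo-3-methylbut-2-ene), CC(C)=CCBr
Why: Directed ortho-metalation occurs at the position flanked by both MOM ethers (cooperative chelation), and the aryllithium should be alkylated at the primary carbon of prenyl bromide by SN2.

**Step 3**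
Reactants: 4 1,3-bis(methoxymethoxy)-2-(3-methylbut-2-en-1-yl)benzene
Product: 6 3,5-bis(methoxymethoxy)-4-(3-methylbut-2-en-1-yl)phenol, via aryl pinacol boronate 5 (not isolated)
Conditions: [Ir(OMe)(cod)]2 (1.5 mol%), 4,4'-di-tert-butyl-2,2'-bipyridine (3 mol%), B2pin2 (0.55 equiv), THF, 60 °C; then 30% aq H2O2, aq NaOH (1 equiv), 0 °C → rt
Reagents that add atoms: hydrogen peroxide, OO
Why: Iridium-catalysed C–H borylation is sterically governed and should select the only C–H with no ortho substituent (para to the prenyl group), and alkaline peroxide oxidation of the C–B bond then gives the phenol without touching the trisubstituted alkene.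

**Step 4**
Reactants: 6 3,5-bis(methoxymethoxy)-4-(3-methylbut-2-en-1-yl)phenol
Product: 8 6-hydroxy-2,4-bis(methoxymethoxy)-3-(3-methylbut-2-en-1-yl)benzaldehyde, via salicyl alcohol magnesium salt 7 (not isolated)
Conditions: MgCl2 (2 equiv), Et3N (4 equiv), (CH2O)n (6 equiv), MeCN, reflux
Reagents that add atoms: paraformaldehyde (as formaldehyde), C=O
Why: Casnati–Skattebøl ortho-formylation: the magnesium phenoxide delivers formaldehyde to the ortho position (both are equivalent) and a second formaldehyde oxidises the hydroxymethyl group by hydride transfer, so formylation should occur only next to the free hydroxyl.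

**Step 5**
Reactants: 8 6-hydroxy-2,4-bis(methoxymethoxy)-3-(3-methylbut-2-en-1-yl)benzaldehyde; 9 4-methoxystyrene
Product: 12 (2S,4S)-4-methoxy-2-(4-methoxyphenyl)-5,7-bis(methoxymethoxy)-6-(3-methylbut-2-en-1-yl)chromane, via dimethyl acetal 10 (not isolated), via oxocarbenium ion 11 (not isolated)
Conditions: HC(OMe)3 (2 equiv), imidodiphosphorimidate Brønsted acid (two homochiral 3,3'-bis[3,5-bis(trifluoromethyl)phenyl]-BINOL units, N-triflyl groups; 5 mol%, enantiomer giving (2S,4S)-12), toluene, rt; then −40 °C, 9 (2 equiv) added slowly; Et3N quench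
Reagents that add atoms: trimethyl orthoformate, COC(OC)OC
Why: Proposed new method: the acid turns 8 and HC(OMe)3 into acetal 10 and ionises it to the ortho-hydroxyaryl oxocarbenium ion 11 (the O-protonated 4-methoxy ortho-quinone methide), which is held in the chiral anion pocket through its phenol O–H···anion hydrogen bond; the terminal CH2 of 9 attacks the carbenium carbon and the phenol oxygen captures the developing para-methoxybenzylic cation in a concerted but strongly asynchronous inverse-electron-demand oxa-[4+2] cycloaddition. The closest known reaction types are the acid-catalysed three-component synthesis of 2,4-cis-4-methoxyflavans from salicylaldehydes, trimethyl orthoformate and styrenes (racemic) and the chiral-Brønsted-acid-catalysed enantioselective cycloaddition of the same oxocarbenium ions with vinyl ethers; enantiocontrol with a styrene is the new element, supported by the known ability of confined imidodiphosphorimidate anions to steer styrene additions to oxocarbenium ions. Ring C is the only ring closed, and it closes by the [4+2] cycloaddition itself (four ring atoms from the oxadiene, two from the alkene; in the stepwise limit a six-membered capture of the benzylic cation by oxygen). C4 is set by the anion, which shields one face of the carbenium carbon, and C2 is set relative to C4 by the endo half-chair transition state that keeps aryl and methoxy cis, so (2S,4S)-12 should result and only C2 has to survive. The step needs regio-, chemo- and enantioselectivity: the single free ortho-hydroxyl of 8 fixes the prenyl group at C6, the donor-substituted styrene puts its aryl on C2 and outruns the less nucleophilic prenyl olefin (whose flanking oxygens are capped so it cannot cyclise), and low temperature with slow addition of 9 should suppress cationic oligomerisation.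

**Step 6**
Reactants: 12 (2S,4S)-4-methoxy-2-(4-methoxyphenyl)-5,7-bis(methoxymethoxy)-6-(3-methylbut-2-en-1-yl)chromane
Product: 13 (2S)-2-(4-methoxyphenyl)-5,7-bis(methoxymethoxy)-6-(3-methylbut-2-en-1-yl)chroman-4-ol (C4 epimers)
Conditions: PPTS (20 mol%), acetone/H2O (5:1), rt
Reagents that add atoms: water, O
Why: SN1 solvolysis of the benzylic methyl ether through the C4 cation, which is stabilised by O1 and the 5- and 7-oxygens, should exchange OMe for OH under acid too mild to cleave the MOM ethers, and C2 is not involved.

**Step 7**
Reactants: 13 (2S)-2-(4-methoxyphenyl)-5,7-bis(methoxymethoxy)-6-(3-methylbut-2-en-1-yl)chroman-4-ol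
Product: 14 (2S)-2-(4-methoxyphenyl)-5,7-bis(methoxymethoxy)-6-(3-methylbut-2-en-1-yl)chroman-4-one
Conditions: Dess–Martin periodinane (1.3 equiv), pyridine (3 equiv), CH2Cl2, 0 °C → rt
Reagents that add atoms: none
Why: Dess–Martin oxidation of the benzylic secondary alcohol should bring both C4 epimers to the same ketone under buffered, base-free conditions that do not open the ring by retro-oxa-Michael reaction, so C2 stays (S).

**Step 8**
Reactants: 14 (2S)-2-(4-methoxyphenyl)-5,7-bis(methoxymethoxy)-6-(3-methylbut-2-en-1-yl)chroman-4-one
Product: 15 (2S)-5,7-dihydroxy-2-(4-methoxyphenyl)-6-(3-methylbut-2-en-1-yl)chroman-4-one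
Conditions: 3 M aq HCl/MeOH (1:10), rt
Reagents that add atoms: none
Why: Acid-catalysed transacetalisation of the two aryl MOM ethers to dimethoxymethane should free both phenols at room temperature, without base (no chalcone pathway) and below the acidity and temperature at which the prenyl group cyclises onto a neighbouring hydroxyl.

**Compound list**
1 | resorcinol (benzene-1,3-diol) | Oc1cccc(O)c1 | starting material
2 | 1,3-bis(methoxymethoxy)benzene | COCOc1cccc(OCOC)c1 | intermediate
3 | 2,6-bis(methoxymethoxy)phenyllithium (formed in the flask) | [Li]c1c(OCOC)cccc1OCOC | intermediate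
4 | 1,3-bis(methoxymethoxy)-2-(3-methylbut-2-en-1-yl)benzene | COCOc1cccc(OCOC)c1CC=C(C)C | intermediate
5 | 2-[3,5-bis(methoxymethoxy)-4-(3-methylbut-2-en-1-yl)phenyl]-4,4,5,5-tetramethyl-1,3,2-dioxaborolane (formed in the flask) | COCOc1cc(B2OC(C)(C)C(C)(C)O2)cc(OCOC)c1CC=C(C)C | intermediate
6 | 3,5-bis(methoxymethoxy)-4-(3-methylbut-2-en-1-yl)phenol | COCOc1cc(O)cc(OCOC)c1CC=C(C)C | intermediate
7 | 2-(hydroxymethyl)-3,5-bis(methoxymethoxy)-4-(3-methylbut-2-en-1-yl)phenol (formed in the flask as its magnesium salt; neutral form shown) | OCc1c(O)cc(OCOC)c(CC=C(C)C)c1OCOC | intermediate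
8 | 6-hydroxy-2,4-bis(methoxymethoxy)-3-(3-methylbut-2-en-1-yl)benzaldehyde | O=Cc1c(O)cc(OCOC)c(CC=C(C)C)c1OCOC | intermediate
9 | 4-methoxystyrene (1-ethenyl-4-methoxybenzene) | C=Cc1ccc(OC)cc1 | starting material
10 | 2-(dimethoxymethyl)-3,5-bis(methoxymethoxy)-4-(3-methylbut-2-en-1-yl)phenol (formed in the flask) | COC(OC)c1c(O)cc(OCOC)c(CC=C(C)C)c1OCOC | intermediate
11 | O-methyl oxocarbenium ion of 8 (O-protonated 4-methoxy ortho-quinone methide; formed in the flask as ion pair with the catalyst anion, cation shown) | C[O+]=Cc1c(O)cc(OCOC)c(CC=C(C)C)c1OCOC | intermediate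
12 | (2S,4S)-4-methoxy-2-(4-methoxyphenyl)-5,7-bis(methoxymethoxy)-6-(3-methylbut-2-en-1-yl)chromane (2,4-cis) | COc1ccc([C@@H]2C[C@H](OC)c3c(cc(OCOC)c(CC=C(C)C)c3OCOC)O2)cc1 | intermediate
13 | (2S)-2-(4-methoxyphenyl)-5,7-bis(methoxymethoxy)-6-(3-methylbut-2-en-1-yl)chroman-4-ol (C4 epimers) | COc1ccc([C@@H]2CC(O)c3c(cc(OCOC)c(CC=C(C)C)c3OCOC)O2)cc1 | intermediate
14 | (2S)-2-(4-methoxyphenyl)-5,7-bis(methoxymethoxy)-6-(3-methylbut-2-en-1-yl)chroman-4-one | COc1ccc([C@@H]2CC(=O)c3c(cc(OCOC)c(CC=C(C)C)c3OCOC)O2)cc1 | intermediate
15 | (2S)-5,7-dihydroxy-2-(4-methoxyphenyl)-6-(3-methylbut-2-en-1-yl)chroman-4-one | COc1ccc([C@@H]2CC(=O)c3c(cc(O)c(CC=C(C)C)c3O)O2)cc1 | target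

**Step count and risks**
Total step count: 8. Longest linear sequence: 8 steps (resorcinol to 15; 4-methoxystyrene enters at step 5).

Steps most likely to fail:

1. Step 5 (Proposed new method). Possible failures: the chiral anion may discriminate poorly between the faces of a styrene that offers no hydrogen-bond handle. A poor cis preference would erode the relay from C4 to C2. The benzylic C2–O bond may ionise reversibly under the strong acid. The styrene may oligomerise cationically, or a MOM ether may be lost. The enantiomeric purity at C2 is to be checked at the stage of 14. Fallback (known chemistry, from 8 and 9, back at 14): the three components are combined under Sc(OTf)3 catalysis (HC(OMe)3, CH2Cl2, rt), which should give racemic 2,4-cis-4-methoxyflavan F1. Hydrolysis as in step 6 should give racemic flavan-4-ol F2, and Dess–Martin oxidation as in step 7 racemic flavanone F3. F3 is then resolved kinetically by asymmetric transfer hydrogenation with RuCl(p-cymene)[(R,R)-TsDPEN] and HCO2H/Et3N, run beyond half conversion. By analogy with aryl ketone reductions, the (2R)-ketone is expected to be reduced faster, to (2R,4R)-cis-flavan-4-ol F4, and the unreacted (2S)-ketone is separated by chromatography as 14.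

2. Step 8. Possible failures: partial racemisation at C2 by acid-promoted ring opening (the para-methoxyphenyl group stabilises a benzylic cation, and the chalcone is accessible), and acid-induced cyclisation of the prenyl group onto the freed 5- or 7-hydroxyl. Fallback (from 14, back at 15): protic acid is avoided by a silyl-exchange deprotection. TMSOTf with 2,2'-bipyridyl in CH2Cl2 at 0 °C should convert both aryl MOM ethers into trimethylsilyl ethers, giving bis(trimethylsilyl) ether F5, which is hydrolysed with water at neutral pH to 15.

3. Step 3. Possible failures: competing hydroboration or isomerisation of the prenyl olefin by the iridium hydride/HBpin formed during borylation, which would lower the yield of 6. Fallback (from 2, back at 6): the oxygen is introduced before the prenyl group. The same borylation on alkene-free 2 should give aryl boronate F6, oxidised in the flask to 3,5-bis(methoxymethoxy)phenol F7. Silylation (TIPSCl, imidazole, DMF) gives triisopropylsilyl ether F8. n-BuLi in THF at 0 °C should lithiate between the two MOM ethers (the bulky silyl ether does not direct) to aryllithium F9, which is alkylated with prenyl bromide to prenylated silyl ether F10. TBAF in THF then removes the silyl group and returns 6.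

**Further compounds**
F1 | step 5 | racemic 2,4-cis-4-methoxy-2-(4-methoxyphenyl)-5,7-bis(methoxymethoxy)-6-(3-methylbut-2-en-1-yl)chromane (both enantiomers shown) | COc1ccc([C@@H]2C[C@H](OC)c3c(cc(OCOC)c(CC=C(C)C)c3OCOC)O2)cc1.COc1ccc([C@H]2C[C@@H](OC)c3c(cc(OCOC)c(CC=C(C)C)c3OCOC)O2)cc1
F2 | step 5 | racemic 2-(4-methoxyphenyl)-5,7-bis(methoxymethoxy)-6-(3-methylbut-2-en-1-yl)chroman-4-ol (C4 epimers) | COc1ccc(C2CC(O)c3c(cc(OCOC)c(CC=C(C)C)c3OCOC)O2)cc1
F3 | step 5 | racemic 2-(4-methoxyphenyl)-5,7-bis(methoxymethoxy)-6-(3-methylbut-2-en-1-yl)chroman-4-one | COc1ccc(C2CC(=O)c3c(cc(OCOC)c(CC=C(C)C)c3OCOC)O2)cc1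
F4 | step 5 | (2R,4R)-2-(4-methoxyphenyl)-5,7-bis(methoxymethoxy)-6-(3-methylbut-2-en-1-yl)chroman-4-ol | COc1ccc([C@H]2C[C@@H](O)c3c(cc(OCOC)c(CC=C(C)C)c3OCOC)O2)cc1
F5 | step 8 | (2S)-2-(4-methoxyphenyl)-6-(3-methylbut-2-en-1-yl)-5,7-bis(trimethylsilyloxy)chroman-4-one | COc1ccc([C@@H]2CC(=O)c3c(cc(O[Si](C)(C)C)c(CC=C(C)C)c3O[Si](C)(C)C)O2)cc1
F6 | step 3 | 2-[3,5-bis(methoxymethoxy)phenyl]-4,4,5,5-tetramethyl-1,3,2-dioxaborolane | COCOc1cc(B2OC(C)(C)C(C)(C)O2)cc(OCOC)c1
F7 | step 3 | 3,5-bis(methoxymethoxy)phenol | COCOc1cc(O)cc(OCOC)c1
F8 | step 3 | [3,5-bis(methoxymethoxy)phenoxy]tri(propan-2-yl)silane | COCOc1cc(O[Si](C(C)C)(C(C)C)C(C)C)cc(OCOC)c1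
F9 | step 3 | [2,6-bis(methoxymethoxy)-4-(triisopropylsilyloxy)phenyl]lithium | [Li]c1c(OCOC)cc(O[Si](C(C)C)(C(C)C)C(C)C)cc1OCOC
F10 | step 3 | [3,5-bis(methoxymethoxy)-4-(3-methylbut-2-en-1-yl)phenoxy]tri(propan-2-yl)silane | COCOc1cc(O[Si](C(C)C)(C(C)C)C(C)C)cc(OCOC)c1CC=C(C)C
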